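The decalin is cut across C5–C10 and C8–C9. Ring B carries the C7 oxygen and the C8 one-carbon branch beside the C9/C10 stereocentres, so it maps onto a C5–C8 2-silyloxydiene and an E-configured C9=C10 dienophile linked through C1–C4. A single auxiliary-controlled intramolecular Diels–Alder reaction of an acyclic trienimide thus closes rings A and B together and sets C5, C9 and C10 with the angular methyl in place. Its precursor is the (S)-4-benzyloxazolidinone imide of an E-3-methyl-2-enoic acid whose chain ends, beyond the gem-dimethyl carbon, in a Z-silyl enol ether diene. C13 is taken from methyl (R)-3-methylglutarate; the 7α-acetoxy-8(17)-ene is developed from the masked C7 ketone.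

Key step: step 10

Remark: labdane numbering is used (ring A = C1–C5 and C10, ring B = C5–C10, side chain C11–C15, C17 on C8, C20 on C10; β = the face of the C10 methyl); 5-iodopent-1-yne, diethyl (2-oxobutyl)phosphonate and methyl (R)-3-methylglutarate are taken as purchased.

Step 1
Reactants: 1 methyl isobutyrate; 2 5-iodopent-1-yne
Product: 4 methyl 2,2-dimethylhept-6-ynoate, via lithium ester enolate 3 (not isolated)
Conditions: LiN(iPr)2, THF, −78 °C (1 in slight excess); then 2, −78 °C → rt
Reagents that add atoms: none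
Why: Alkylation of the lithium ester enolate (SN2 at the primary iodide) creates the quaternary C4 with its two methyl groups, the enolate being used in slight excess because the terminal alkyne can quench part of it.

Step 2
Reactants: 4 methyl 2,2-dimethylhept-6-ynoate
Product: 5 2,2-dimethylhept-6-yn-1-ol
Conditions: LiAlH4, Et2O, 0 °C → rt
Reagents that add atoms: none
Why: Hydride reduction of the ester with LiAlH4 gives the neopentyl-type primary alcohol, the isolated terminal alkyne being inert under these conditions.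

Step 3
Reactants: 5 2,2-dimethylhept-6-yn-1-ol
Product: 6 tert-butyl[(2,2-dimethylhept-6-yn-1-yl)oxy]dimethylsilane
Conditions: tert-butyldimethylsilyl chloride, imidazole, DMF, rt
Reagents that add atoms: tert-butyldimethylsilyl chloride, CC(C)(C)[Si](C)(C)Cl
Why: Silyl ether formation masks the hydroxyl group, which would otherwise consume the aluminium and acylating reagents of the next two steps.

Step 4
Reactants: 6 tert-butyl[(2,2-dimethylhept-6-yn-1-yl)oxy]dimethylsilane
Product: 9 (E)-8-[(tert-butyldimethylsilyl)oxy]-3,7,7-trimethyloct-2-enoic acid, via (E)-alkenyldimethylalane 7 (not isolated), via lithium alkenylalanate 8 (not isolated)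
Conditions: Me3Al (2.5 equiv), Cp2ZrCl2 (0.25 equiv), CH2Cl2, 0 °C → rt; volatiles removed; n-BuLi, THF, −78 °C; CO2, −78 °C → rt; cold 1 M HCl
Reagents that add atoms: trimethylaluminium, C[Al](C)C; carbon dioxide, O=C=O
Why: Negishi carboalumination (Cp2ZrCl2-catalysed syn addition of methyl and aluminium, methyl to the internal carbon) followed by carboxylation of the derived lithium alanate with retention gives the E-3-methyl-2-enoic acid, which fixes the C9=C10 geometry that later relates C9 to C10.

Step 5
Reactants: 9 (E)-8-[(tert-butyldimethylsilyl)oxy]-3,7,7-trimethyloct-2-enoic acid; 10 (S)-4-benzyloxazolidin-2-one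
Product: 12 (S)-4-benzyl-3-{(E)-8-[(tert-butyldimethylsilyl)oxy]-3,7,7-trimethyloct-2-enoyl}oxazolidin-2-one, via mixed pivalic anhydride 11 (not isolated)
Conditions: pivaloyl chloride, Et3N, THF, −20 °C; then 10, LiCl, −20 °C → rt
Reagents that add atoms: none
Why: N-Acylation of the oxazolidinone through the mixed pivalic anhydride under LiCl/Et3N activation installs the chiral auxiliary without a strong base, so the γ-acidic 3-methylenoyl unit keeps its E geometry.

Step 6
Reactants: 12 (S)-4-benzyl-3-{(E)-8-[(tert-butyldimethylsilyl)oxy]-3,7,7-trimethyloct-2-enoyl}oxazolidin-2-one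
Product: 13 (S)-4-benzyl-3-[(E)-8-hydroxy-3,7,7-trimethyloct-2-enoyl]oxazolidin-2-one
Conditions: HF·pyridine, pyridine, THF, 0 °C → rt
Reagents that add atoms: none
Why: Fluoride-mediated desilylation frees the primary alcohol while the imide and the trisubstituted alkene stay intact.

Step 7
Reactants: 13 (S)-4-benzyl-3-[(E)-8-hydroxy-3,7,7-trimethyloct-2-enoyl]oxazolidin-2-one
Product: 14 (S)-4-benzyl-3-[(E)-3,7,7-trimethyl-8-oxooct-2-enoyl]oxazolidin-2-one
Conditions: Dess–Martin periodinane, CH2Cl2, rt
Reagents that add atoms: none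
Why: Dess–Martin oxidation converts the neopentyl-type alcohol into the non-enolisable aldehyde under neutral conditions that spare the imide.

Step 8
Reactants: 14 (S)-4-benzyl-3-[(E)-3,7,7-trimethyl-8-oxooct-2-enoyl]oxazolidin-2-one; 15 diethyl (2-oxobutyl)phosphonate
Product: 16 (S)-4-benzyl-3-[(2E,8E)-3,7,7-trimethyl-10-oxododeca-2,8-dienoyl]oxazolidin-2-one
Conditions: LiCl, iPr2NEt, MeCN, rt
Reagents that add atoms: none
Why: Horner–Wadsworth–Emmons olefination with the β-ketophosphonate under LiCl/amine conditions gives the E-enone (C5=C6), the weak base leaving the imide untouched.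

Step 9
Reactants: 16 (S)-4-benzyl-3-[(2E,8E)-3,7,7-trimethyl-10-oxododeca-2,8-dienoyl]oxazolidin-2-one
Product: 17 (S)-4-benzyl-3-[(2E,8E,10Z)-10-(tert-butyldimethylsilyloxy)-3,7,7-trimethyldodeca-2,8,10-trienoyl]oxazolidin-2-one
Conditions: tert-butyldimethylsilyl triflate (1.2 equiv), Et3N, CH2Cl2, −78 → 0 °C
Reagents that add atoms: tert-butyldimethylsilyl trifluoromethanesulfonate, CC(C)(C)[Si](C)(C)OS(=O)(=O)C(F)(F)F
Why: Soft enolisation (silyl triflate/amine) of the ethyl ketone, whose other α-side (C4) is quaternary, gives the 2-silyloxydiene with Z enol ether geometry because the methyl group avoids the allylic strain of the inside position.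

Step 10
Reactants: 17 (S)-4-benzyl-3-[(2E,8E,10Z)-10-(tert-butyldimethylsilyloxy)-3,7,7-trimethyldodeca-2,8,10-trienoyl]oxazolidin-2-one
Product: 18 (S)-4-benzyl-3-{[(1S,2R,4aS,8aS)-3-(tert-butyldimethylsilyloxy)-2,5,5,8a-tetramethyl-1,2,4a,5,6,7,8,8a-octahydronaphthalen-1-yl]carbonyl}oxazolidin-2-one
Conditions: Me2AlCl (1.5 equiv), 2,6-di-tert-butylpyridine (0.2 equiv), CH2Cl2, −30 → 0 °C; aq. NaHCO3
Reagents that add atoms: none
Why: Excess Me2AlCl gives a cationic Me2Al chelate of the two imide carbonyls, which locks the s-cis enoyl imide and lowers its LUMO, so that the tethered Z-2-silyloxydiene adds in a concerted, asynchronous [4+2] cycloaddition; the closest known reaction type is the Lewis-acid-promoted intramolecular Diels–Alder reaction of 2,7,9-decatrienoyl oxazolidinones to trans-fused bicycles. Ring B (C5–C10) is closed as the new cyclohexene by both new bonds (C5–C10 and C8–C9), and ring A (C1–C5, C10) is closed at the same moment by the C5–C10 bond around the four-carbon tether. C9 and C10 are set by the auxiliary (attack on the Cα face anti to the benzyl group of the chelated (S)-oxazolidinone) and the cis relation between C11 and the C10 methyl by the E dienophile; C5 is set by the carbonyl-endo transition state, which keeps the tether exo and gives the trans fusion, and C8 by the Z enol ether (methyl outside, hence cis to C11; it is equilibrated later). The step needs regiocontrol against the polarisation of the silyloxydiene (whose nucleophilic C8 must bond to the α-carbon C9), which the short C1–C4 tether enforces, and endo and facial control, which the chelate and the auxiliary supply, while the C4 gem-dimethyl group helps the chain to fold. Because the β,β-disubstituted dienophile is less reactive than the usual cases, the temperature is raised only as far as the enol silane tolerates, with a hindered pyridine present to trap adventitious HCl.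

Step 11
Reactants: 18 cycloadduct imide
Product: 19 [(1S,2R,4aS,8aS)-3-(tert-butyldimethylsilyloxy)-2,5,5,8a-tetramethyl-1,2,4a,5,6,7,8,8a-octahydronaphthalen-1-yl]methanol
Conditions: LiBH4, MeOH (1 equiv), Et2O, 0 °C
Reagents that add atoms: none
Why: Reductive cleavage of the N-acyloxazolidinone by LiBH4 at the exocyclic carbonyl gives the C11 alcohol and returns the auxiliary, the silyl enol ether serving as a hydride-stable mask of the C7 ketone.

Step 12
Reactants: 19 C11 alcohol
Product: 20 (1S,2R,4aS,8aS)-3-(tert-butyldimethylsilyloxy)-2,5,5,8a-tetramethyl-1,2,4a,5,6,7,8,8a-octahydronaphthalene-1-carbaldehyde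
Conditions: Dess–Martin periodinane, pyridine, CH2Cl2, 0 °C → rt
Reagents that add atoms: none
Why: Pyridine-buffered Dess–Martin oxidation gives the C11 aldehyde without acid that could hydrolyse the enol silane or epimerise C9.

Step 13
Reactants: 21 methyl (R)-3-methylglutarate [(R)-5-methoxy-3-methyl-5-oxopentanoic acid]
Product: 22 methyl (S)-4-bromo-3-methylbutanoate
Conditions: HgO, Br2, CCl4, reflux, dark
Reagents that add atoms: bromine, BrBr
Why: The Cristol–Firth variant of the Hunsdiecker bromodecarboxylation replaces the free carboxyl group by bromine through an acyl hypobromite and a primary radical, and the methyl-bearing stereocentre, one carbon away from the radical, is retained (R becomes S only through the change in priorities).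

Step 14
Reactants: 22 methyl (S)-4-bromo-3-methylbutanoate
Product: 23 [(S)-4-methoxy-2-methyl-4-oxobutyl]triphenylphosphonium bromide
Conditions: PPh3, MeCN, reflux
Reagents that add atoms: triphenylphosphine, c1ccccc1P(c1ccccc1)c1ccccc1
Why: SN2 quaternisation of triphenylphosphine by the primary bromide gives the phosphonium salt for the Wittig reaction.

Step 15
Reactants: 20 C11 aldehyde; 23 [(S)-4-methoxy-2-methyl-4-oxobutyl]triphenylphosphonium bromide
Product: 25 methyl (11Z,13S)-7-(tert-butyldimethylsilyloxy)-8αH-labda-6,11-dien-15-oate, via phosphorus ylide 24 (not isolated)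
Conditions: 23, NaN(SiMe3)2, THF, −78 → 0 °C; then 20, −78 °C → rt
Reagents that add atoms: none
Why: Wittig olefination with the non-stabilised ylide joins C11 to C12 (Z-alkene expected, geometry irrelevant), addition at low temperature being faster than enolisation of the hindered aldehyde, and C13 arrives with the configuration of the chiral-pool fragment.

Step 16
Reactants: 25 methyl (11Z,13S)-7-(tert-butyldimethylsilyloxy)-8αH-labda-6,11-dien-15-oate
Product: 28 methyl (13R)-7-oxo-8βH-labdan-15-oate (8α-methyl), via saturated enol silane 26 (not isolated), via 8β-methyl ketone 27 (not isolated)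
Conditions: H2 (1 atm), 10% Pd/C, EtOAc, rt; filter; then NaOMe (cat.), MeOH, rt
Reagents that add atoms: none
Why: Heterogeneous catalytic hydrogenation saturates the disubstituted C11=C12 alkene in preference to the trisubstituted enol silane, and methoxide then cleaves the silyl enol ether and equilibrates the ketone through its C8 enolate to the equatorial 8α-methyl epimer (base-mediated epimerisation), which is free of the 1,3-diaxial contact with the C10 methyl.

Step 17
Reactants: 28 methyl (13R)-7-oxo-8βH-labdan-15-oate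
Product: 29 methyl (13R)-7α-hydroxy-8βH-labdan-15-oate
Conditions: LiBH(s-Bu)3, THF, −78 °C; then H2O2, pH 7 buffer, 0 °C
Reagents that add atoms: none
Why: Reduction with the bulky borohydride LiBH(s-Bu)3 delivers hydride along the equatorial trajectory and so sets the axial 7α-hydroxyl, cis to the 8α-methyl, while the ester survives at −78 °C.

Step 18
Reactants: 29 methyl (13R)-7α-hydroxy-8βH-labdan-15-oate
Product: 30 methyl (13R)-labd-7-en-15-oate
Conditions: POCl3, pyridine, 0 → 50 °C
Reagents that add atoms: none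
Why: E2 dehydration through the axial 7α-dichlorophosphate removes the antiperiplanar axial tertiary H8β (Zaitsev orientation) and gives the trisubstituted C7=C8 alkene.

Step 19
Reactants: 30 methyl (13R)-labd-7-en-15-oate
Product: 31 methyl (13R)-7α,8α-epoxylabdan-15-oate
Conditions: 3-chloroperoxybenzoic acid, NaHCO3, CH2Cl2, 0 °C
Reagents that add atoms: 3-chloroperoxybenzoic acid, OOC(=O)c1cccc(Cl)c1
Why: Prilezhaev epoxidation takes place on the α face, opposite the axial C10 methyl, and so places the epoxide oxygen α at C7 and C8.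

Step 20
Reactants: 31 methyl (13R)-7α,8α-epoxylabdan-15-oate
Product: 33 (13R)-7α-hydroxylabd-8(17)-en-15-oic acid, via 7α-hydroxy methyl ester 32 (not isolated)
Conditions: Al(OiPr)3, toluene, reflux; aqueous work-up; then LiOH, THF/MeOH/H2O, rt; 1 M HCl to pH 3, 0 °C
Reagents that add atoms: lithium hydroxide, [Li+].[OH-]
Why: Aluminium isopropoxide-mediated isomerisation of the epoxide to the allylic alcohol (oxygen bound to aluminium, syn removal of a C17 methyl proton as the C8–O bond breaks) gives the 8(17)-ene with the C7–O bond, hence 7α, untouched, and saponification of the crude ester in the same step makes any ester exchange with isopropoxide irrelevant.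

Step 21
Reactants: 33 (13R)-7α-hydroxylabd-8(17)-en-15-oic acid
Product: 35 (13R)-7α-acetoxylabd-8(17)-en-15-oic acid, via acetoxy mixed anhydride 34 (not isolated)
Conditions: Ac2O, pyridine, DMAP (cat.), rt; then H2O, rt
Reagents that add atoms: acetic anhydride, CC(=O)OC(C)=O
Why: DMAP-catalysed acetylation esterifies the axial 7α-hydroxyl, and the mixed anhydride formed at the carboxyl group is hydrolysed selectively by water because an anhydride is far more labile than a secondary acetate.

Compound list
1 | methyl isobutyrate | CC(C)C(=O)OC | starting material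
2 | 5-iodopent-1-yne | C#CCCCI | starting material
3 | lithium 1-methoxy-2-methylprop-1-en-1-olate (enolate of 1) | [Li+].COC([O-])=C(C)C | intermediate
4 | methyl 2,2-dimethylhept-6-ynoate | C#CCCCC(C)(C)C(=O)OC | intermediate
5 | 2,2-dimethylhept-6-yn-1-ol | C#CCCCC(C)(C)CO | intermediate
6 | tert-butyl[(2,2-dimethylhept-6-yn-1-yl)oxy]dimethylsilane | C#CCCCC(C)(C)CO[Si](C)(C)C(C)(C)C | intermediate
7 | (E)-{7-[(tert-butyldimethylsilyl)oxy]-2,6,6-trimethylhept-1-en-1-yl}dimethylalane | CC(C)(C)[Si](C)(C)OCC(C)(C)CCC/C(C)=C/[Al](C)C | intermediate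
8 | lithium butyl{(E)-7-[(tert-butyldimethylsilyl)oxy]-2,6,6-trimethylhept-1-en-1-yl}dimethylaluminate | [Li+].CCCC[Al-](C)(C)/C=C(C)/CCCC(C)(C)CO[Si](C)(C)C(C)(C)C | intermediate
9 | (E)-8-[(tert-butyldimethylsilyl)oxy]-3,7,7-trimethyloct-2-enoic acid | CC(C)(C)[Si](C)(C)OCC(C)(C)CCC/C(C)=C/C(=O)O | intermediate
10 | (S)-4-benzyloxazolidin-2-one | O=C1OC[C@H](Cc2ccccc2)N1 | starting material
11 | (E)-8-[(tert-butyldimethylsilyl)oxy]-3,7,7-trimethyloct-2-enoic pivalic anhydride | CC(C)(C)[Si](C)(C)OCC(C)(C)CCC/C(C)=C/C(=O)OC(=O)C(C)(C)C | intermediate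
12 | (S)-4-benzyl-3-{(E)-8-[(tert-butyldimethylsilyl)oxy]-3,7,7-trimethyloct-2-enoyl}oxazolidin-2-one | CC(C)(C)[Si](C)(C)OCC(C)(C)CCC/C(C)=C/C(=O)N1[C@@H](Cc2ccccc2)COC1=O | intermediate
13 | (S)-4-benzyl-3-[(E)-8-hydroxy-3,7,7-trimethyloct-2-enoyl]oxazolidin-2-one | OCC(C)(C)CCC/C(C)=C/C(=O)N1[C@@H](Cc2ccccc2)COC1=O | intermediate
14 | (S)-4-benzyl-3-[(E)-3,7,7-trimethyl-8-oxooct-2-enoyl]oxazolidin-2-one | O=CC(C)(C)CCC/C(C)=C/C(=O)N1[C@@H](Cc2ccccc2)COC1=O | intermediate
15 | diethyl (2-oxobutyl)phosphonate | CCC(=O)CP(=O)(OCC)OCC | starting material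
16 | (S)-4-benzyl-3-[(2E,8E)-3,7,7-trimethyl-10-oxododeca-2,8-dienoyl]oxazolidin-2-one | CCC(=O)/C=C/C(C)(C)CCC/C(C)=C/C(=O)N1[C@@H](Cc2ccccc2)COC1=O | intermediate
17 | (S)-4-benzyl-3-[(2E,8E,10Z)-10-(tert-butyldimethylsilyloxy)-3,7,7-trimethyldodeca-2,8,10-trienoyl]oxazolidin-2-one (key-step precursor) | C/C=C(O[Si](C)(C)C(C)(C)C)/C=C/C(C)(C)CCC/C(C)=C/C(=O)N1[C@@H](Cc2ccccc2)COC1=O | intermediate
18 | (S)-4-benzyl-3-{[(1S,2R,4aS,8aS)-3-(tert-butyldimethylsilyloxy)-2,5,5,8a-tetramethyl-1,2,4a,5,6,7,8,8a-octahydronaphthalen-1-yl]carbonyl}oxazolidin-2-one (trans-decalin; 5α-H, 8β-methyl, 9β-acyl, 10β-methyl; C6=C7 enol silane) | C[C@H]1C(O[Si](C)(C)C(C)(C)C)=C[C@H]2C(C)(C)CCC[C@]2(C)[C@H]1C(=O)N3[C@@H](Cc4ccccc4)COC3=O | intermediate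
19 | [(1S,2R,4aS,8aS)-3-(tert-butyldimethylsilyloxy)-2,5,5,8a-tetramethyl-1,2,4a,5,6,7,8,8a-octahydronaphthalen-1-yl]methanol | C[C@H]1C(O[Si](C)(C)C(C)(C)C)=C[C@H]2C(C)(C)CCC[C@]2(C)[C@H]1CO | intermediate
20 | (1S,2R,4aS,8aS)-3-(tert-butyldimethylsilyloxy)-2,5,5,8a-tetramethyl-1,2,4a,5,6,7,8,8a-octahydronaphthalene-1-carbaldehyde | C[C@H]1C(O[Si](C)(C)C(C)(C)C)=C[C@H]2C(C)(C)CCC[C@]2(C)[C@H]1C=O | intermediate
21 | methyl (R)-3-methylglutarate [(R)-5-methoxy-3-methyl-5-oxopentanoic acid] | OC(=O)C[C@@H](C)CC(=O)OC | starting material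
22 | methyl (S)-4-bromo-3-methylbutanoate | BrC[C@@H](C)CC(=O)OC | intermediate
23 | [(S)-4-methoxy-2-methyl-4-oxobutyl]triphenylphosphonium bromide | [Br-].COC(=O)C[C@H](C)C[P+](c1ccccc1)(c1ccccc1)c1ccccc1 | intermediate
24 | methyl (S)-3-methyl-4-(triphenyl-λ5-phosphanylidene)butanoate | COC(=O)C[C@H](C)C=P(c1ccccc1)(c1ccccc1)c1ccccc1 | intermediate
25 | methyl (11Z,13S)-7-(tert-butyldimethylsilyloxy)-8αH-labda-6,11-dien-15-oate | C[C@H]1C(O[Si](C)(C)C(C)(C)C)=C[C@H]2C(C)(C)CCC[C@]2(C)[C@H]1/C=C\[C@@H](C)CC(=O)OC | intermediate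
26 | methyl (13R)-7-(tert-butyldimethylsilyloxy)-8αH-labd-6-en-15-oate | C[C@H]1C(O[Si](C)(C)C(C)(C)C)=C[C@H]2C(C)(C)CCC[C@]2(C)[C@H]1CC[C@@H](C)CC(=O)OC | intermediate
27 | methyl (13R)-7-oxo-8αH-labdan-15-oate (8β-methyl) | C[C@H]1C(=O)C[C@H]2C(C)(C)CCC[C@]2(C)[C@H]1CC[C@@H](C)CC(=O)OC | intermediate
28 | methyl (13R)-7-oxo-8βH-labdan-15-oate (8α-methyl) | C[C@@H]1C(=O)C[C@H]2C(C)(C)CCC[C@]2(C)[C@H]1CC[C@@H](C)CC(=O)OC | intermediate
29 | methyl (13R)-7α-hydroxy-8βH-labdan-15-oate | C[C@@H]1[C@H](O)C[C@H]2C(C)(C)CCC[C@]2(C)[C@H]1CC[C@@H](C)CC(=O)OC | intermediate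
30 | methyl (13R)-labd-7-en-15-oate | CC1=CC[C@H]2C(C)(C)CCC[C@]2(C)[C@H]1CC[C@@H](C)CC(=O)OC | intermediate
31 | methyl (13R)-7α,8α-epoxylabdan-15-oate | C[C@@]12O[C@@H]1C[C@H]3C(C)(C)CCC[C@]3(C)[C@H]2CC[C@@H](C)CC(=O)OC | intermediate
32 | methyl (13R)-7α-hydroxylabd-8(17)-en-15-oate | C=C1[C@H](O)C[C@H]2C(C)(C)CCC[C@]2(C)[C@H]1CC[C@@H](C)CC(=O)OC | intermediate
33 | (13R)-7α-hydroxylabd-8(17)-en-15-oic acid | C=C1[C@H](O)C[C@H]2C(C)(C)CCC[C@]2(C)[C@H]1CC[C@@H](C)CC(=O)O | intermediate
34 | acetic (13R)-7α-acetoxylabd-8(17)-en-15-oic anhydride | C=C1[C@H](OC(C)=O)C[C@H]2C(C)(C)CCC[C@]2(C)[C@H]1CC[C@@H](C)CC(=O)OC(C)=O | intermediate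
35 | (13R)-7α-acetoxylabd-8(17)-en-15-oic acid, (5S,7R,9R,10S,13R) | C=C1[C@H](OC(C)=O)C[C@H]2C(C)(C)CCC[C@]2(C)[C@H]1CC[C@@H](C)CC(=O)O | target

Total steps: 21. Longest linear sequence: 19 steps (steps 1–12 and 15–21, from methyl isobutyrate); the phosphonium salt is made in a 2-step branch (steps 13 and 14).

Steps most likely to fail

Step 10. What may go wrong: the stoichiometric aluminium Lewis acid cleaves or protonates the silyl enol ether before the poorly reactive β,β-disubstituted dienophile has cyclised, or facial control through the chelate is incomplete. The fallback replaces auxiliary control by catalyst control, a known mode for trienoyl oxazolidinones. It sets out from acid 9, which is coupled through mixed anhydride 11 with unsubstituted oxazolidin-2-one to the achiral silyl ether imide F1. Desilylation to the hydroxy imide F2, Dess–Martin oxidation to the aldehyde imide F3, Horner–Wadsworth–Emmons reaction with 15 to the enone imide F4 and silylation to the achiral trienimide F5 repeat steps 6 to 9. F5 is then cyclised in CH2Cl2 at room temperature with a catalytic amount of the cationic complex of divalent copper with (R,R)-2,2'-isopropylidenebis(4-tert-butyl-2-oxazoline), [Cu(t-Bu-box)](SbF6)2, a much milder Lewis acid that tolerates enol silanes, to the achiral-imide cycloadduct F6. The ligand enantiomer is chosen so that the same Cα face is attacked as in step 10. LiBH4 reduction of F6 comes back to the route at alcohol 19.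

Step 15. What may go wrong: addition to the neopentyl-type aldehyde is slow, so the basic ylide enolises C9 (epimerisation) or the aldehyde is returned unchanged. The fallback builds the chain stepwise with small, weakly basic stabilised phosphonates and sets C13 by a catalyst. It sets out from aldehyde 20. Horner–Wadsworth–Emmons reaction with dimethyl (2-oxopropyl)phosphonate (LiCl, iPr2NEt, MeCN) should give the E-enone F7, and hydrogenation over Pd/C the saturated methyl ketone F8. A second Horner–Wadsworth–Emmons reaction with trimethyl phosphonoacetate (NaH, THF) should give, after removal of the minor Z isomer, the E-enoate F9. Copper hydride-catalysed asymmetric conjugate reduction (Cu(OAc)2, the enantiomer of p-Tol-BINAP that the established correlation for E-enoates assigns to the 13R product, polymethylhydrosiloxane, t-BuOH) then comes back to the route at ester 26, the intermediate of step 16, which is taken on to 28 with NaOMe.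

Step 18. What may go wrong: elimination runs toward C6, or substitution by chloride competes with elimination. The fallback removes a regiodefined enol triflate reductively and does not eliminate the alcohol. It sets out from ketone 28. Silylation under equilibrating conditions (Me3SiCl, NaI, Et3N, MeCN) should give the more substituted C7=C8 trimethylsilyl enol ether F10. CsF and PhNTf2 convert it regiospecifically into the enol triflate F11, and reduction with Pd(OAc)2/PPh3, HCO2H and Et3N in DMF comes back to the route at alkene 30.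

Further compounds
F1 | step 10 | 3-{(E)-8-[(tert-butyldimethylsilyl)oxy]-3,7,7-trimethyloct-2-enoyl}oxazolidin-2-one | CC(C)(C)[Si](C)(C)OCC(C)(C)CCC/C(C)=C/C(=O)N1CCOC1=O
F2 | step 10 | 3-[(E)-8-hydroxy-3,7,7-trimethyloct-2-enoyl]oxazolidin-2-one | OCC(C)(C)CCC/C(C)=C/C(=O)N1CCOC1=O
F3 | step 10 | 3-[(E)-3,7,7-trimethyl-8-oxooct-2-enoyl]oxazolidin-2-one | O=CC(C)(C)CCC/C(C)=C/C(=O)N1CCOC1=O
F4 | step 10 | 3-[(2E,8E)-3,7,7-trimethyl-10-oxododeca-2,8-dienoyl]oxazolidin-2-one | CCC(=O)/C=C/C(C)(C)CCC/C(C)=C/C(=O)N1CCOC1=O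
F5 | step 10 | 3-[(2E,8E,10Z)-10-(tert-butyldimethylsilyloxy)-3,7,7-trimethyldodeca-2,8,10-trienoyl]oxazolidin-2-one | C/C=C(O[Si](C)(C)C(C)(C)C)/C=C/C(C)(C)CCC/C(C)=C/C(=O)N1CCOC1=O
F6 | step 10 | 3-{[(1S,2R,4aS,8aS)-3-(tert-butyldimethylsilyloxy)-2,5,5,8a-tetramethyl-1,2,4a,5,6,7,8,8a-octahydronaphthalen-1-yl]carbonyl}oxazolidin-2-one | C[C@H]1C(O[Si](C)(C)C(C)(C)C)=C[C@H]2C(C)(C)CCC[C@]2(C)[C@H]1C(=O)N3CCOC3=O
F7 | step 15 | (11E)-7-(tert-butyldimethylsilyloxy)-8αH-14,15-dinorlabda-6,11-dien-13-one | C[C@H]1C(O[Si](C)(C)C(C)(C)C)=C[C@H]2C(C)(C)CCC[C@]2(C)[C@H]1/C=C/C(C)=O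
F8 | step 15 | 7-(tert-butyldimethylsilyloxy)-8αH-14,15-dinorlabd-6-en-13-one | C[C@H]1C(O[Si](C)(C)C(C)(C)C)=C[C@H]2C(C)(C)CCC[C@]2(C)[C@H]1CCC(C)=O
F9 | step 15 | methyl (13E)-7-(tert-butyldimethylsilyloxy)-8αH-labda-6,13-dien-15-oate | C[C@H]1C(O[Si](C)(C)C(C)(C)C)=C[C@H]2C(C)(C)CCC[C@]2(C)[C@H]1CC/C(C)=C/C(=O)OC
F10 | step 18 | methyl (13R)-7-(trimethylsilyloxy)labd-7-en-15-oate | CC1=C(O[Si](C)(C)C)C[C@H]2C(C)(C)CCC[C@]2(C)[C@H]1CC[C@@H](C)CC(=O)OC
F11 | step 18 | methyl (13R)-7-(trifluoromethanesulfonyloxy)labd-7-en-15-oate | CC1=C(OS(=O)(=O)C(F)(F)F)C[C@H]2C(C)(C)CCC[C@]2(C)[C@H]1CC[C@@H](C)CC(=O)OC
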